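Time sorts these flasks into rungs, and I read the rungs off the earlier runs.

| setting | spring | noon | summer | dusk | Friday's | Tuesday's | Wednesday's | Thursday's |
|---|---|---|---|---|---|---|---|---|
| G | 10 mM | 14 mM | 22 mM | 10 mM | 10 mM | 10 mM (fed, over 1.5 min) | 10 mM | 10 mM |
| J | 20 mM | 20 mM | 20 mM | 10 mM | 20.0 mM (in portions, 5, over 1.5 min) | 20.0 mM | 20.0 mM (fed, over 1.5 min) | 20.0 mM |
| remark | run made earlier | run made earlier | run made earlier | run made earlier | first portion at the start, last at 1.5 min | all else is in the flask from the start; the feed brings no volume worth counting | all else is in the flask from the start; the feed brings no volume worth counting | everything together at the start |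
| time |  |  |  |  | 2.5 min | 2.5 min | 2.5 min | 2.5 min |

- spring (time / s: X / %, G / %): 10.0: 0, 91.7; 15.0: 0, 87.7; 25.0: 2.4, 79.9; 50.0: 12.1, 63.8; 90.0: 21.1, 43.7
- noon (time / min: X / %, G / %): 0.200: 0, 90.0; 0.667: 7.0, 71.0; 1.33: 16.3, 47.3; 2.00: 25.8, 31.4; 2.50: 27.2, 21.2
- summer (time / min: X / %, G / %): 0.200: 2.0, 89.6; 0.667: 5.7, 70.2; 1.33: 11.7, 48.3; 2.00: 17.9, 31.3; 2.50: 21.0, 21.7
- dusk (time / min: X / %, G / %): 0.200: 0, 89.2; 0.667: 3.7, 70.9; 1.33: 11.5, 50.8; 2.00: 19.7, 34.2; 2.50: 22.4, 25.0

(standard deviation of a reading: 1 percentage point)



- the flask that comes out highest in amount of X, in percent of the G charged, or "all alike" when all lie within 1.5 percentage points (Friday's / Tuesday's / Wednesday's / Thursday's / all alike)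
- X at the end, in percent of the G charged, Friday's
- X at the end, in percent of the G charged, Tuesday's
- X at the end, in percent of the G charged, Wednesday's
- X at the end, in percent of the G charged, Thursday's

The first rung is a lag: at 15.0 s the spring run, which has Thursday's charges, holds G at 87.7 % and X at 0 %, so G first goes into something I cannot see. The next rung is the loss of G, which I read from the same run as a first-order constant:

k = ln(G at 10.0 s / G at 90.0 s) / elapsed time = 0.556 /min

The lifetime of G is then 1.80 min, of the same order as the feed of 1.5 min. The last rung is the rise of X, which I take between 0.667 min and 2.00 min. The summer run gives 2.01 mM/min and the noon run 1.97 mM/min, although the charges of G differ. I therefore freeze this rate for runs with J at 20 mM and call it the draw, a net rise of X as the readings show it. With J at 10 mM the dusk run draws 1.20 mM/min.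

Over the first 1.5 min, my reckoning of the mean rate at which G leaves gives:

Thursday's: inflow = c_G (1 − exp(−k t)) / t = 3.77 mM/min, over the draw 1.87

Tuesday's: inflow = c_G (1 − (1 − exp(−k t)) / (k t)) / t = 2.14 mM/min, over the draw 1.07

This ratio of inflow to draw is the load. Tuesday's inflow is close to the draw, while Thursday's exceeds it, so I set Tuesday's X near Thursday's. Wednesday's and Friday's hold J back, and the dusk run draws less, so I set them lower.

The forecast names Thursday's, with Thursday's 33 %, Friday's 26 %, Wednesday's 25 % and Tuesday's 25 %, since feeding G “delays intermediate formation by about 0.75 min”. On Tuesday's, my reckoning and the forecast differ.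

The flask gives Thursday's as highest, with Thursday's 35.6 %, Tuesday's 33.6 %, Friday's 25.3 % and Wednesday's 25.0 %.

    G → E (k = 0.00852 /s)
    J → Q (k = 0.00662 /s)
    E + Q → X (k = 7.47 /M/s)
    2 E → D (k = 10.7 /M/s)
    G + X → L (k = 0.703 /M/s)

At 2.50 min, D stands at 10.8 % in Tuesday's and 23.1 % in Thursday's. Wednesday's has Thursday's G charge, so it has the load 1.87 if held against the same draw. Charged with 40 mM of G, Wednesday's flask has, against that same draw, the load 7.49 and ends with D at 53.7 % and X at 8.31 %, which is 3.32 mM of X.

The numbers in the tables stem from a simulated flask on assumed constants.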